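In a one-step world, dissolved substrate and reagent join to target at a rate k[dissolved substrate][reagent], target falls back at a rate k'[target], and the flask stops moving when the two rates are equal. The ratio [target]/([dissolved substrate][reagent]) then stands at k/k'. Our flask is more than that step, as solid substrate falls from 84.5% to 34.7% in the alpha run, but that ratio can still be read from the runs.

in all of them: solid substrate 19 mM
- delta: reagent 24.7 mM; protic impurity 0.95 mM; run made earlier
- alpha: reagent 24.7 mM; protic impurity 1.4 mM; run made earlier
- zeta: reagent 49 mM; protic impurity 1.9 mM; run made earlier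
- flask: reagent 24.7 mM; protic impurity 1.90 mM; time 10 d

| run | time / d | target / % | dissolved substrate / % | solid substrate / % |
|---|---|---|---|---|
| delta | 1.67 | 6.2 | 12.7 | 76.0 |
| delta | 3.00 | 11.1 | 18.5 | 65.0 |
| delta | 5.00 | 16.3 | 23.9 | 51.2 |
| delta | 6.00 | 17.8 | 26.6 | 46.2 |
| delta | 8.00 | 20.9 | 29.6 | 37.1 |
| alpha | 0.625 | 1.9 | 6.3 | 84.5 |
| alpha | 2.08 | 7.7 | 15.0 | 70.1 |
| alpha | 4.00 | 14.0 | 20.9 | 55.6 |
| alpha | 6.00 | 18.0 | 26.1 | 43.8 |
| alpha | 8.00 | 20.7 | 29.0 | 34.7 |
| zeta | 0.625 | 2.5 | 5.4 | 81.9 |
| zeta | 2.08 | 11.8 | 11.3 | 66.5 |
| zeta | 4.00 | 22.2 | 16.7 | 48.5 |
| zeta | 6.00 | 30.3 | 22.3 | 35.2 |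
| zeta | 8.00 | 35.9 | 25.8 | 23.3 |

(standard deviation of a reading: 0.3 percentage points)

- as a solid, counted per litre of solution: solid substrate
- at the start none of the solid substrate is in solution
- dissolved substrate means what is dissolved; the solid is not counted in it

1. the target standing at 10 d, as a percentage of the solid substrate charged
2. concentration of dissolved substrate in solution at 5.0 d, in percent of saturation
3. the change that raises the amount of target at 10 d, in percent of the solid substrate charged most ("none" if none brings more than 2 percentage points) (Tuesday's / Wednesday's / Monday's / none)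
4. amount of target at 10 d, in percent of the solid substrate charged, after Tuesday's

- Tuesday's: doubling the amount of reagent, all else as stated
- Wednesday's: doubling the dissolution coefficient of the solid substrate, all else as stated
- Monday's: doubling the solubility of the solid substrate, all else as stated

We take free reagent as the charge minus what sits in target. Alpha at its last reading gives 34.4 L mol⁻¹ for the holding number, target over dissolved substrate times free reagent, which is the reaction quotient of this step. At 2.08 d alpha gave 22.1 L mol⁻¹ and at 6.00 d 32.4 L mol⁻¹, so the number climbs, and its climb slows. Delta, with less protic impurity, ends at 34.1 L mol⁻¹. Zeta, with twice the reagent and 1.9 mM of protic impurity, ends at 33.0 L mol⁻¹. These are readings, but they are close, so we carry the number to our flask.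

We extend alpha's last step of dissolved substrate once more and get 31.9% at 10 d. Solving the holding number for target, with the flask's charges, gives 22.4%.

The forecast says “The flask is alpha with slightly more impurity” and gives 22.4% (21.3% to 23.6%). It puts dissolved substrate at 55% of saturation at 5.0 d, names Tuesday's as the best change, and expects 39.9% after it.

The flask gives 22.1% of target at 10 d. Its dissolved substrate stands at 58.6% of saturation at 5.0 d. The best change is Tuesday's, and after it the target stands at 40.0%.

    solid substrate ⇌ dissolved substrate, rate k1*(cs1 - [dissolved substrate]) while solid is left; crystals form when [dissolved substrate] > cs1 (solubility = 7.80 mM, k = 0.0140 h⁻¹)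
    dissolved substrate + reagent ⇌ target (K = 36.0 L mol⁻¹, k = 1.30 L mol⁻¹ h⁻¹)
    2 dissolved substrate → side product (k = 0.250 L mol⁻¹ h⁻¹)
    reagent → decomposition product (k = 1.20 × 10⁻⁵ h⁻¹)
    solid substrate + protic impurity → quenched substrate (k = 23.0 L mol⁻¹ h⁻¹)

At 10 d the step to target, taken alone and both ways together, relaxes with a half-life of 0.411 d, shorter than the time of the run. Put the flask's dissolved substrate and free reagent at that time into the holding number, and it returns 21.7% of target. The same flask charged with 4.8 mM of solid substrate holds 33.3% dissolved and 94.2% of its reagent. There the number returns 26.7% of that charge, and that flask stands at 28.3%.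

The earlier runs and the new flask were computed with constants of no real substance; noise was put on by code.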